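**Retrosynthetic overview**
1. The target is a 20-membered diaryl ether cyclophane. Ring A carries the ether O on C1', the bridge on C3' and OH on C5'. Ring B carries the ether O on C1, OH on C2 and C4, and the bridge on C6. The bridge is fourteen CH2 groups, and the last step cleaves three methyl ethers.
2. Key disconnection: the bonds C3'(ring A)–CH2 and C6(ring B)–CH2 are cut in one move. This leaves commercial tetradeca-1,13-diene (all fourteen bridge carbons) and a simple diaryl ether with Br on ring A and Cl on ring B. In the forward direction this is a one-pot double hydroboration and double B-alkyl Suzuki–Miyaura stapling. C3'–CH2 forms first between the two partners, and C6–CH2 forms last and closes the macrocycle.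
3. Enabling feature: the bridge is an unbranched, unfunctionalised (CH2)14 chain whose ends sit on two very different aryl carbons. C3' of ring A lies between two C–H positions. C6 of ring B lies ortho to the ether oxygen on C1 and meta to the oxygens on C2 and C4. Placing Br on C3' and Cl on C6 turns this difference into a fixed order of bond formation.
4. The diaryl ether comes from an Ullmann-type O-arylation of 2-chloro-4,6-dimethoxyphenol with 1-bromo-3-iodo-5-methoxybenzene. The phenol comes from 1-chloro-3,5-dimethoxybenzene by Vilsmeier–Haack formylation and Baeyer–Villiger oxidation. C1–O is thus installed where the ring is nucleophilic, while C6, which electrophilic substitution cannot reach, carries its chlorine from the start.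
5. Ring order: both benzene rings are bought. The only ring formed is the 20-membered macrocycle, in step 4.

Key step: step 4

Remark: the target has no stereocentre and no C=C bond, so no stereochemical element has to be set and the SMILES strings need no stereo descriptors.

Step 1
Reactants: 1 1-chloro-3,5-dimethoxybenzene
Product: 3 2-chloro-4,6-dimethoxybenzaldehyde, via aryl iminium salt 2 (not isolated)
Conditions: POCl3 (1.5 equiv), DMF, 0 °C to 90 °C; then ice-water, rt
Reagents that add atoms: N,N-dimethylformamide, CN(C)C=O; water, O
Why: Vilsmeier–Haack formylation, in which the chloroiminium ion should attack the position para to one methoxy group and ortho to the other, which is less crowded than the position between the two methoxy groups, as is usual for 5-substituted resorcinol dimethyl ethers.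

Step 2
Reactants: 3 2-chloro-4,6-dimethoxybenzaldehyde
Product: 5 2-chloro-4,6-dimethoxyphenol, via aryl formate 4 (not isolated)
Conditions: mCPBA (1.3 equiv), CH2Cl2, 0 °C to rt; acid washed out; then K2CO3 (10 mol%), MeOH, rt
Reagents that add atoms: 3-chloroperoxybenzoic acid (mCPBA), OOC(=O)c1cccc(Cl)c1
Why: Baeyer–Villiger (Dakin-type) oxidation, in which the electron-rich aryl group with ortho and para methoxy donors migrates in preference to hydride in the peracid adduct, and the aryl formate is then cleaved by base-catalysed methanolysis.

Step 3
Reactants: 5 2-chloro-4,6-dimethoxyphenol; 6 1-bromo-3-iodo-5-methoxybenzene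
Product: 7 2-(3-bromo-5-methoxyphenoxy)-1-chloro-3,5-dimethoxybenzene
Conditions: CuI (10 mol%), picolinic acid (20 mol%), K3PO4 (2 equiv), 6 (1.3 equiv), DMSO, 85 °C, argon
Reagents that add atoms: none
Why: Ullmann-type copper-catalysed O-arylation, in which the C–I bond of 6 reacts well ahead of C–Br and C–Cl, the picolinate ligand system is established for di-ortho-substituted phenols, and the inert atmosphere protects the electron-rich phenol.

Step 4
Reactants: 7 2-(3-bromo-5-methoxyphenoxy)-1-chloro-3,5-dimethoxybenzene; 8 tetradeca-1,13-diene
Product: 11 macrocyclic trimethyl ether, via bis-borane 9 (not isolated), via omega-boryl aryl chloride 10 (not isolated)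
Conditions: 8 (1.3 equiv), 9-BBN dimer (1.3 equiv), THF, 0 °C to rt; then Pd2(dba)3 (5 mol%), SPhos (20 mol%), 3 M aq K3PO4 (6 equiv), THF (about 1 mM), 65 °C, 7 added by syringe pump over 20 h, argon
Reagents that add atoms: none
Why: Anti-Markovnikov hydroboration of both vinyl groups of 8 gives bis-borane 9, and each molecule of 7 that enters the dilute, borane-rich flask undergoes oxidative addition of zerovalent palladium at the unhindered ring A C–Br bond, transmetalation from a base-activated boron end of 9 and reductive elimination to give 10. Since no C–Br bond is then left in solution, the SPhos-ligated zerovalent palladium inserts into the ring B C6–Cl bond of 10, the tethered B-alkyl group is transferred intramolecularly through a 21-membered palladacycle, and C(sp2)–C(sp3) reductive elimination forms the C6(ring B)–CH2 bond and so closes the 20-membered ring (end-to-end closure of a strain-free polymethylene chain). The closest known reaction types are the B-alkyl Suzuki–Miyaura macrocyclisation and the preparation of [n]cyclophanes from bis(9-BBN) adducts of alpha,omega-dienes and dihaloarenes, and the coupling of B-alkyl-9-BBN reagents with ortho-substituted, electron-rich aryl chlorides is established for dialkylbiarylphosphine ligands. No stereocentre is formed. The step needs a fixed site order and an intramolecular second coupling: the order is secured by Br against Cl and by the ortho aryloxy group that shields C6, and the ring closure by the slow inverse addition, which keeps 7 and 10 at a very low stationary concentration, together with a borane concentration near 1 mM, well below the effective molarity (about 10^-2 M) typical of large polymethylene rings. An acetate-free palladium source and 65 °C are chosen so that the ring B arylpalladium species does not attack the flanked ortho C–H bonds of ring A by concerted metalation-deprotonation.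

Step 5
Reactants: 11 macrocyclic trimethyl ether
Product: 13 target triphenol CNP0173380.0, via tris(dibromoboryl) ether 12 (not isolated)
Conditions: BBr3 (6 equiv), CH2Cl2, −78 °C to rt, argon; then H2O, 0 °C
Reagents that add atoms: none
Why: Lewis acid mediated cleavage of aryl methyl ethers, in which BBr3 binds each methoxy oxygen, bromide removes the methyl group by SN2 attack, the diaryl ether (no sp3 C–O bond) stays intact, and hydrolysis of the boryl ethers should release the three phenols.

**Compound list**
1 | 1-chloro-3,5-dimethoxybenzene | COc1cc(Cl)cc(OC)c1 | starting material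
2 | (2-chloro-4,6-dimethoxybenzylidene)dimethyliminium dichlorophosphate (not isolated) | C[N+](C)=Cc1c(Cl)cc(OC)cc1OC.[O-]P(=O)(Cl)Cl | intermediate
3 | 2-chloro-4,6-dimethoxybenzaldehyde | O=Cc1c(Cl)cc(OC)cc1OC | intermediate
4 | 2-chloro-4,6-dimethoxyphenyl formate (not isolated) | O=COc1c(Cl)cc(OC)cc1OC | intermediate
5 | 2-chloro-4,6-dimethoxyphenol | Oc1c(Cl)cc(OC)cc1OC | intermediate
6 | 1-bromo-3-iodo-5-methoxybenzene | COc1cc(Br)cc(I)c1 | starting material
7 | 2-(3-bromo-5-methoxyphenoxy)-1-chloro-3,5-dimethoxybenzene | COc1cc(Br)cc(Oc2c(Cl)cc(OC)cc2OC)c1 | intermediate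
8 | tetradeca-1,13-diene | C=CCCCCCCCCCCCC=C | starting material
9 | 1,14-bis(9-borabicyclo[3.3.1]nonan-9-yl)tetradecane (not isolated) | C(CCCCCCCCCCCCCB1C2CCCC1CCC2)B1C2CCCC1CCC2 | intermediate
10 | 2-{3-[14-(9-borabicyclo[3.3.1]nonan-9-yl)tetradecyl]-5-methoxyphenoxy}-1-chloro-3,5-dimethoxybenzene (not isolated) | COc1cc(CCCCCCCCCCCCCCB2C3CCCC2CCC3)cc(Oc2c(Cl)cc(OC)cc2OC)c1 | intermediate
11 | macrocyclic trimethyl ether: 20-membered ring made of ring A C1'-C2'-C3', fourteen CH2, ring B C6-C1 and the ether O, with OMe on C5', C2 and C4 | COc1cc2cc(c1)Oc1c(OC)cc(OC)cc1CCCCCCCCCCCCCC2 | intermediate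
12 | the same macrocycle with OBBr2 in place of each OMe (not isolated) | BrB(Br)Oc1cc2cc(c1)Oc1c(OB(Br)Br)cc(OB(Br)Br)cc1CCCCCCCCCCCCCC2 | intermediate
13 | CNP0173380.0: the same macrocycle with OH on C5', C2 and C4 | Oc1cc2cc(c1)Oc1c(O)cc(O)cc1CCCCCCCCCCCCCC2 | target

**Totals:** total step count is 5. The longest linear sequence is 5 steps (1 to 13). Compounds 6 and 8 are bought and enter directly.

**Steps most likely to fail**

**Step 4.**
- The second coupling may run between molecules instead of within one. This can happen by capture of the ring B arylpalladium species by free borane, or by double capping of one chain.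
- Oxidative addition at the hindered C–Cl bond may lag, so that the open intermediate accumulates and oligomerises.
- Palladium may turn to C–H activation of ring A.
- The fallback sets out from 7 and 8 and comes back to the route at 10. It replaces the one-pot stapling by a linear sequence in which the two couplings are separated by an isolation.
- Diene 8 (4 equiv) is treated with one B–H equivalent of 9-BBN to give mainly the mono-adduct 9-(tetradec-13-en-1-yl)-9-borabicyclo[3.3.1]nonane F1.
- F1 is coupled with 7 at normal concentration under Pd(dppf)Cl2, K3PO4, THF/DMF/H2O, 50 °C, a catalyst system that leaves aryl chlorides untouched. This gives 1-chloro-3,5-dimethoxy-2-[3-methoxy-5-(tetradec-13-en-1-yl)phenoxy]benzene F2, which is purified.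
- Hydroboration of pure F2 with 9-BBN then gives 10 as the only boron species in the flask. Slow addition of this solution to Pd2(dba)3, SPhos and aq K3PO4 in THF at 65 °C closes the same bond to 11 with no external borane competing.

**Step 3.**
- C–O bond formation at the di-ortho-substituted phenoxide may be slow.
- The C–Br bond may start to react as well.
- The electron-rich phenol may be lost by oxidation at 85 °C.
- The fallback sets out from 6 (with 5) and comes back at 7. It exchanges copper catalysis for a metal-free aryl transfer from trivalent iodine.
- Compound 6 is oxidised at iodine with mCPBA and TsOH·H2O in MeCN to 1-bromo-3-[hydroxy(tosyloxy)-λ3-iodanyl]-5-methoxybenzene F3.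
- F3 is trapped in the same flask by 1,3,5-trimethoxybenzene to give (3-bromo-5-methoxyphenyl)(2,4,6-trimethoxyphenyl)iodonium tosylate F4.
- Phenol 5 is deprotonated (K2CO3 or KOt-Bu, MeCN or THF, rt to 50 °C) and arylated by ligand coupling at iodine. This tolerates di-ortho substitution, leaves C–Br and C–Cl alone and transfers the less electron-rich aryl group, giving 7.

**Step 5.**
- Cleavage of the three ethers may stop part-way.
- The electron-rich triphenol may degrade by oxidation or acid during Lewis acid treatment and quench.
- The fallback sets out from 7 and comes back at 13. The methyl ethers are exchanged for benzyl ethers before the ring is made, so the route ends under neutral conditions.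
- Compound 7 is demethylated in a pyridinium chloride melt (190 °C) to 4-(3-bromo-5-hydroxyphenoxy)-5-chlorobenzene-1,3-diol F5.
- F5 is benzylated (BnBr, K2CO3, DMF) to 1,5-bis(benzyloxy)-2-[3-(benzyloxy)-5-bromophenoxy]-3-chlorobenzene F6.
- F6 is stapled with 9 exactly as in step 4. It passes through the non-isolated tribenzyl omega-boryl aryl chloride F7 and gives the macrocyclic tribenzyl ether F8.
- Hydrogenolysis of F8 (H2, Pd/C, EtOAc/EtOH, rt) gives 13.

**Further compounds**
F1 | step 4 | 9-(tetradec-13-en-1-yl)-9-borabicyclo[3.3.1]nonane | C=CCCCCCCCCCCCCB1C2CCCC1CCC2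
F2 | step 4 | 1-chloro-3,5-dimethoxy-2-[3-methoxy-5-(tetradec-13-en-1-yl)phenoxy]benzene | C=CCCCCCCCCCCCCc1cc(OC)cc(Oc2c(Cl)cc(OC)cc2OC)c1
F3 | step 3 | 1-bromo-3-[hydroxy(tosyloxy)-λ3-iodanyl]-5-methoxybenzene | COc1cc(Br)cc(c1)I(O)OS(=O)(=O)c1ccc(C)cc1
F4 | step 3 | (3-bromo-5-methoxyphenyl)(2,4,6-trimethoxyphenyl)iodonium tosylate | COc1cc(Br)cc([I+]c2c(OC)cc(OC)cc2OC)c1.Cc1ccc(cc1)S(=O)(=O)[O-]
F5 | step 5 | 4-(3-bromo-5-hydroxyphenoxy)-5-chlorobenzene-1,3-diol | Oc1cc(Br)cc(Oc2c(Cl)cc(O)cc2O)c1
F6 | step 5 | 1,5-bis(benzyloxy)-2-[3-(benzyloxy)-5-bromophenoxy]-3-chlorobenzene | Brc1cc(OCc2ccccc2)cc(Oc2c(Cl)cc(OCc3ccccc3)cc2OCc2ccccc2)c1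
F7 | step 5 | tribenzyl omega-boryl aryl chloride (benzyl analogue of 10, not isolated) | Clc1cc(OCc2ccccc2)cc(OCc2ccccc2)c1Oc1cc(OCc2ccccc2)cc(CCCCCCCCCCCCCCB2C3CCCC2CCC3)c1
F8 | step 5 | macrocyclic tribenzyl ether (benzyl analogue of 11) | C(Oc1cc2cc(c1)Oc1c(OCc3ccccc3)cc(OCc3ccccc3)cc1CCCCCCCCCCCCCC2)c1ccccc1
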